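**Assumption:** target 7 has no stereocentre, and its 18-membered ring is taken as conformationally mobile (no isolable atropisomers), so there is no enantiomer to select and no step needs stereocontrol.

## Retrosynthetic overview

1. 7 ⇒ perrottetin E (6): cut the diaryl ether between the ring-D oxygen and the ring-A carbon para to OH. This oxidative phenol C–O coupling closes the 18-membered ring, the only ring formed.
2. 6 ⇒ 2 × lunularin (5): cut the ether between the ring-B oxygen and the ring-C carbon ortho to OH (intermolecular oxidative phenol C–O coupling). Both couplings run in one flask on unprotected 5.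
3. 5 ⇒ 4-acetoxystyrene (1) + 3-bromophenol (2) by one-pot hydroboration / B-alkyl Suzuki coupling / acetate cleavage.
4. Ring labels: unit 1 = A (3-hydroxyphenyl) + B (4-oxyphenyl); unit 2 = C (4-hydroxyphenyl) + D (3-oxyphenyl). The four benzene rings are bought; the macrocycle is formed last.

## Route

Step 1
Reactants: 1 4-acetoxystyrene (4-ethenylphenyl acetate); 2 3-bromophenol
Product: 5 lunularin (3-[2-(4-hydroxyphenyl)ethyl]phenol), via 4-[2-(9-borabicyclo[3.3.1]nonan-9-yl)ethyl]phenyl acetate 3 (not isolated), via 4-[2-(9-borabicyclo[3.3.1]nonan-9-yl)ethyl]phenol 4 (not isolated)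
Conditions: 1, 9-BBN (0.5 M in THF, 1.1 equiv), 0 °C → rt, 3 h; then 2 (0.9 equiv), PdCl2(dppf) (3 mol %), 3 M aq NaOH (5 equiv), THF, 65 °C, 12 h; aq NH4Cl
Reagents that add atoms: 9-BBN (9-borabicyclo[3.3.1]nonane), B1C2CCCC1CCC2 (its boron and C8 ring are carried in 3 and 4 only; in 5 it leaves hydrogen alone)
Why: Anti-Markovnikov hydroboration of the styrene with 9-BBN puts boron on the terminal carbon, aqueous NaOH saponifies the aryl acetate and activates the borane, and B-alkyl Suzuki–Miyaura coupling with the aryl bromide gives the bibenzyl directly; no stereocentre arises.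

Step 2
Reactants: 5 lunularin (two molecules)
Product: 7 target macrocycle, via perrottetin E 6 (not isolated)
Conditions: (i) [Cu(OH)(TMEDA)]2Cl2 (5 mol %), O2 (1 atm, reduced to water), THF–toluene 1:1, 0.3 M, 25 °C, stopped at ca. 35% conversion of 5; (ii) diluted into toluene to ≤1 mM, Cu(iPr3tacn)Cl2 (10 mol %), 2,6-diphenylpyridine (1 equiv), O2, 40 °C, 24 h; aq EDTA wash, silica, then reversed-phase HPLC (5 recovered)
Reagents that add atoms: none
Why: Proposed new method: two dehydrogenative phenol C–O couplings in sequence (biomimetic oxidative phenol coupling; closest known types are the Cu/amine–O2 C–O coupling of phenols used for poly(phenylene oxide) and the para-selective Cu(triazacyclononane)/O2 "controlled-radical" coupling of m-cresol and 4-phenoxyphenol) – in (i) fast phenoxyl/phenol hydrogen exchange places the radical on the p-alkylphenol ring (O–H bond about 2 kcal/mol weaker than in the m-alkyl ring), whose para position is blocked, so Cu-bound phenoxyls join O to ortho-C and tautomerise to 6, and in (ii) at ≤1 mM the bulky Cu(tacn) centre, which binds the ortho-aryloxy phenol of ring C poorly, couples the two unhindered m-alkylphenol rings O(ring D) to para-C(ring A) and closes the 18-membered ring; no stereocentre is formed.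

## Compound list

1 | 4-acetoxystyrene (4-ethenylphenyl acetate) | CC(=O)Oc1ccc(C=C)cc1 | starting material
2 | 3-bromophenol | Oc1cccc(Br)c1 | starting material
3 | 4-[2-(9-borabicyclo[3.3.1]nonan-9-yl)ethyl]phenyl acetate (formed in the flask) | CC(=O)Oc1ccc(CCB2C3CCCC2CCC3)cc1 | intermediate
4 | 4-[2-(9-borabicyclo[3.3.1]nonan-9-yl)ethyl]phenol (in the flask as its sodium phenoxide/hydroxyborate) | Oc1ccc(CCB2C3CCCC2CCC3)cc1 | intermediate
5 | lunularin, 3-[2-(4-hydroxyphenyl)ethyl]phenol | Oc1ccc(CCc2cccc(O)c2)cc1 | intermediate
6 | perrottetin E, 2-{4-[2-(3-hydroxyphenyl)ethyl]phenoxy}-4-[2-(3-hydroxyphenyl)ethyl]phenol (formed in the flask) | Oc1cccc(CCc2ccc(Oc3cc(CCc4cccc(O)c4)ccc3O)cc2)c1 | intermediate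
7 | target macrocycle: perrottetin E with its ring-D oxygen bonded to the ring-A carbon para to OH (18-membered bis(bibenzyl) bis(diaryl ether) diol, achiral) | Oc1ccc2c(c1)CCc1ccc(cc1)Oc1cc(ccc1O)CCc1cccc(c1)O2 | target

## Totals and risks

Total step count: 2. Longest linear sequence: 2.

The route has only two steps, so both are ranked and there is no third step to name.

Step 2 is by far the most likely to fail; a realistic isolated yield of 7 is in the low single digits, with unreacted 5 recovered. In stage (i) the p-alkylphenoxyl can couple through carbon (biphenyl and Pummerer-ketone-type dimers) and the m-alkylphenol ring can enter early, giving isomeric open dimers and oligomers. In stage (ii) the isomeric 18-membered macrocycle, in which the ring-A oxygen adds to ring D, is expected in an amount similar to 7 and must be removed by HPLC. The 4-aryloxyphenol unit of 7 is also more easily oxidised than 5. The fallback makes the first diaryl ether by Ullmann coupling and keeps only the ring closure oxidative; it sets out from 2 and comes back to the route at 6.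
- MOMCl/iPr2NEt in CH2Cl2 converts 2 into 1-bromo-3-(methoxymethoxy)benzene F1.
- Hydroboration of 1 with 9-BBN (again through 3 and 4) and Suzuki coupling with F1 under the step-1 conditions gives 4-[2-(3-(methoxymethoxy)phenyl)ethyl]phenol F2.
- NBS with catalytic iPr2NH in CH2Cl2 at 0 °C brominates ortho to the free OH, giving 2-bromo-4-[2-(3-(methoxymethoxy)phenyl)ethyl]phenol F3.
- MOMCl/iPr2NEt then gives 2-bromo-1-(methoxymethoxy)-4-[2-(3-(methoxymethoxy)phenyl)ethyl]benzene F4.
- CuI, N,N-dimethylglycine and Cs2CO3 in dioxane at 100 °C couple F2 with F4 to perrottetin E tris(methoxymethyl) ether F5.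
- HCl in MeOH at 50 °C removes the three MOM groups to give 6, which is then isolated pure and closed to 7 under stage (ii) of step 2 alone.

This removes the dimerisation mixture but not the competing closure onto ring D.

Step 1 is the second risk: oxidative addition into the bromophenoxide can be slow, and the alkylborane can be lost by protodeboronation or β-hydride elimination. The fallback is a Heck/hydrogenation sequence that sets out from 1 and 2 and comes back at 5. Pd(OAc)2, P(o-tol)3 and Et3N in DMF at 100 °C give (E)-4-[2-(3-hydroxyphenyl)ethenyl]phenyl acetate F6. H2 over Pd/C in MeOH gives 4-[2-(3-hydroxyphenyl)ethyl]phenyl acetate F7. Catalytic K2CO3 in MeOH then cleaves the acetate to 5.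

## Further compounds

F1 | step 2 | 1-bromo-3-(methoxymethoxy)benzene | COCOc1cccc(Br)c1
F2 | step 2 | 4-[2-(3-(methoxymethoxy)phenyl)ethyl]phenol | COCOc1cccc(CCc2ccc(O)cc2)c1
F3 | step 2 | 2-bromo-4-[2-(3-(methoxymethoxy)phenyl)ethyl]phenol | COCOc1cccc(CCc2ccc(O)c(Br)c2)c1
F4 | step 2 | 2-bromo-1-(methoxymethoxy)-4-[2-(3-(methoxymethoxy)phenyl)ethyl]benzene | COCOc1cccc(CCc2ccc(OCOC)c(Br)c2)c1
F5 | step 2 | perrottetin E tris(methoxymethyl) ether | COCOc1cccc(CCc2ccc(Oc3cc(CCc4cccc(OCOC)c4)ccc3OCOC)cc2)c1
F6 | step 1 | (E)-4-[2-(3-hydroxyphenyl)ethenyl]phenyl acetate | CC(=O)Oc1ccc(/C=C/c2cccc(O)c2)cc1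
F7 | step 1 | 4-[2-(3-hydroxyphenyl)ethyl]phenyl acetate | CC(=O)Oc1ccc(CCc2cccc(O)c2)cc1
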